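**Strategy.** The plan cuts the 6-oxabicyclo[3.2.1]octane at C1–C8 and at O6–C5. The quaternary carbon C1 is bonded to a methyl group, to carbinol carbon C2 and to the bridge methylene C7. This is the substitution pattern of the α-carbon of a 2-methyl-3-oxo ester. C5 and C8 are the two ends of an (E)-trisubstituted alkene. One oxidative radical cyclisation closes the carbocycle C1–C2–C3–C4–C5–C8 and lets the C7 ester capture C5 as the O6 bridge (ring C1–C7–O6–C5–C8). It also sets C1, C5 and C8 and expels the chiral alcohol. Its precursor is the open-chain (+)-8-phenylmenthyl (E)-2,6-dimethyl-3,10-dioxoundec-6-enoate, built from (E)-geranylacetone by a propionate aldol.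

Key step: step 7

Atom labels: C1–C5, O6, C7 and C8 follow the 6-oxabicyclo[3.2.1]octane numbering of the target. C9–C13 are the side-chain carbons counted from C8, and C11 carries the methyl group.

Assumption: the C1 radical is taken to react with its two carbonyl groups anti and the phenyl ring of the auxiliary stacked on one face, which for the (+)-alcohol leaves open the face leading to the (1S,5S,8R) keto lactone; if the sense proved opposite, (−)-8-phenylmenthol would be used in step 4 with no other change.

Step 1
Reactants: 1 (E)-geranylacetone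
Product: 2 (5E)-9-bromo-10-hydroxy-6,10-dimethylundec-5-en-2-one (racemic)
Conditions: NBS (1.05 equiv), THF/H2O, 0 °C
Reagents that add atoms: N-bromosuccinimide, O=C1CCC(=O)N1Br; water, O
Why: Bromohydrin formation by electrophilic addition: in the aqueous medium the exposed terminal alkene should be brominated ahead of the internal one, water opens the bromonium ion at the tertiary carbon, and the racemic C–Br centre does not matter because that carbon becomes the aldehyde carbon in step 3.

Step 2
Reactants: 2 bromohydrin
Product: 3 (5E)-9,10-epoxy-6,10-dimethylundec-5-en-2-one (racemic)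
Conditions: K2CO3, MeOH, rt
Reagents that add atoms: none
Why: Intramolecular Williamson-type closure, in which the tertiary alkoxide displaces the neighbouring bromide, should give the terminal epoxide while the ketone and the internal (E)-alkene are inert to K2CO3/MeOH.

Step 3
Reactants: 3 terminal epoxide
Product: 5 (4E)-4-methyl-8-oxonon-4-enal, via glycol 4 (not isolated)
Conditions: H5IO6 (1.2 equiv), THF/H2O, 0 °C → rt
Reagents that add atoms: none
Why: Periodic acid hydrolyses the epoxide to glycol 4 and cleaves it in the same flask (Malaprade glycol cleavage) without touching the ketone or the internal alkene, so the (E) geometry needed in step 7 is carried over unchanged.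

Step 4
Reactants: 6 (+)-8-phenylmenthol; 7 propionyl chloride
Product: 8 (1S,2R,5S)-8-phenylmenthyl propionate
Conditions: Et3N (1.5 equiv), DMAP (0.1 equiv), CH2Cl2, 0 °C → rt
Reagents that add atoms: none
Why: DMAP-catalysed O-acylation lets the acid chloride esterify the hindered secondary alcohol at oxygen, so the three stereocentres of the auxiliary are not involved.

Step 5
Reactants: 8 8-phenylmenthyl propionate; 5 keto aldehyde
Product: 10 8-phenylmenthyl (6E)-3-hydroxy-2,6-dimethyl-10-oxoundec-6-enoate (mixture at the two new centres), via lithium enolate 9 (not isolated)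
Conditions: LiN(iPr)2 (1.05 equiv), THF, −78 °C; 5 (1.1 equiv), −78 °C; AcOH quench at −78 °C
Reagents that add atoms: none
Why: Aldol addition of a preformed lithium ester enolate: at −78 °C the aldehyde reacts far faster than the methyl ketone, the enolate is the limiting component and the cold acidic quench prevents retro-aldol, while the two new centres may form as a mixture because one is oxidised in step 6 and the other becomes a planar radical in step 7.

Step 6
Reactants: 10 aldol
Product: 11 (1S,2R,5S)-8-phenylmenthyl (6E)-2,6-dimethyl-3,10-dioxoundec-6-enoate (epimers at the α-carbon)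
Conditions: Dess–Martin periodinane (1.3 equiv), CH2Cl2, 0 °C → rt
Reagents that add atoms: none
Why: Dess–Martin oxidation of the secondary carbinol under neutral conditions should give the 3-oxo ester without retro-aldol cleavage or movement of the alkene, and the epimeric α-carbon is irrelevant for step 7.

Step 7
Reactants: 11 8-phenylmenthyl 2-methyl-3-oxo ester
Product: 13 (1S,5S,8R)-1,5-dimethyl-8-(3-oxobutyl)-6-oxabicyclo[3.2.1]octane-2,7-dione, via dialkoxycarbenium acetate 12 (not isolated)
Conditions: Mn(OAc)3·2H2O (2.3 equiv), Cu(OAc)2·H2O (0.2 equiv), degassed AcOH (0.05 M), 35 °C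
Reagents that add atoms: water, O (hydrate water of the salts; becomes the C7 carbonyl oxygen)
Why: Trivalent manganese oxidises the enol of 11 to the planar, electrophilic C1 radical, which bonds to the less substituted alkene carbon C8; the tertiary C5 radical is oxidised by divalent copper (itself regenerated by trivalent manganese) to the C5 cation, the carbonyl oxygen of the C7 ester adds to it to give ion 12, and hydrate water attacks C7 so that the tetrahedral intermediate expels 8-phenylmenthol 6 and leaves lactone 13. The closest known reaction type is the Mn(OAc)3/Cu(OAc)2 oxidative free-radical cyclisation of unsaturated 2-alkyl-3-oxo esters, which is established for 8-phenylmenthyl esters and is known to finish as a lactone when an ester lies cis to the tertiary cation. The carbocycle C1–C2–C3–C4–C5–C8 closes 6-endo-trig through a chair that holds the C2 carbonyl group inside the ring, and the lactone ring C1–C7–O6–C5–C8 closes as a five-membered ring by 1,3-diaxial attack of the ester oxygen on the trigonal C5. C1 is set by the auxiliary, whose phenyl ring covers one face of the radical so that C8 bonds to the open face; C8 is set by the (E)-alkene, which keeps C9 anti to C4 and therefore equatorial, in combination with the axial ester; C5 follows from C1 because the tethered oxygen reaches only the face of the cation syn to C7. The step needs 6-endo regiochemistry, an axial ester, one radical face and an untouched methyl ketone, and these are secured by the methyl group on C5 (it blocks 5-exo attack and makes the 6-endo radical tertiary), by the dipole-minimised radical conformer in which C2=O eclipses the C1 methyl group and the ester stands anti to it, by the 8-phenylmenthyl group, and by the fact that Mn(OAc)3 does not enolise a simple ketone at this temperature. No chelating Lewis acid is added, because a chelate would hold the two carbonyl groups syn and turn the ester equatorial, out of reach of C5.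

Step 8
Reactants: 13 keto lactone
Product: 14 (1S,5S,8R)-8-(3-hydroxybutyl)-1,5-dimethyl-6-oxabicyclo[3.2.1]octane-2,7-diol (lactol; epimers at C2 C7 C11)
Conditions: iBu2AlH (5 equiv), CH2Cl2, −78 °C; MeOH, then aq. potassium sodium tartrate
Reagents that add atoms: none
Why: Hydride reduction with iBu2AlH: at −78 °C both ketones go to carbinols and the γ-lactone stops at the lactol because its tetrahedral aluminium alkoxide survives until the quench, so the sensitive 3-oxo lactone is removed at once, and the new centres may be mixtures since C7 is reduced further in step 9 and C2 and C11 are re-oxidised in step 10.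

Step 9
Reactants: 14 lactol diol
Product: 15 (1R,5S,8R)-8-(3-hydroxybutyl)-1,5-dimethyl-6-oxabicyclo[3.2.1]octan-2-ol (epimers at C2 C11)
Conditions: Et3SiH (5 equiv), BF3·OEt2 (3 equiv), CH2Cl2, −78 → −20 °C
Reagents that add atoms: none
Why: Ionic reduction of a lactol: BF3·OEt2 activates the C7 hydroxyl as a leaving group and Et3SiH delivers hydride to C7, which makes the ether methylene without breaking the C5–O6 bond, while simple secondary carbinols are inert to the silane, the C2 hydroxyl could reach C7 only through an oxetane, and no acetal protecting group, which these reagents would also reduce, is present.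

Step 10
Reactants: 15 diol ether
Product: 16 (1R,5S,8R)-1,5-dimethyl-8-(3-oxobutyl)-6-oxabicyclo[3.2.1]octan-2-one
Conditions: Dess–Martin periodinane (2.6 equiv), CH2Cl2, 0 °C → rt
Reagents that add atoms: none
Why: Double Dess–Martin oxidation returns both secondary carbinols to ketones and so erases the epimeric mixtures, the ether bridge is inert, and no epimerisable stereocentre lies next to either carbonyl group.

Step 11
Reactants: 16 diketone ether
Product: 17 ethyl (2E)-5-[(1R,5S,8R)-1,5-dimethyl-2-oxo-6-oxabicyclo[3.2.1]octan-8-yl]-3-methylpent-2-enoate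
Conditions: (iPrO)2P(O)CH2CO2Et (1.5 equiv), NaH (1.4 equiv), THF, 0 °C → rt; chromatographic removal of the (Z) isomer
Reagents that add atoms: ethyl 2-(diisopropoxyphosphoryl)acetate, CCOC(=O)CP(=O)(OC(C)C)OC(C)C
Why: Horner–Wadsworth–Emmons olefination: the stabilised phosphonate anion should condense with the open methyl ketone only, because the C2 ketone is flanked by quaternary C1 and is too hindered for this weak nucleophile, and the bulky isopropyl phosphonate esters favour the (E)-enoate.

Step 12
Reactants: 17 keto enoate
Product: 18 (1R,2R,5S,8R)-8-[(3E)-5-hydroxy-3-methylpent-3-en-1-yl]-1,5-dimethyl-6-oxabicyclo[3.2.1]octan-2-ol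
Conditions: LiAlH4 (2 equiv), Et2O, −20 → 0 °C; aq. potassium sodium tartrate
Reagents that add atoms: none
Why: LiAlH4 reduction takes the enoate by 1,2-addition to the allylic alcohol with retention of the (E) geometry and reduces the C2 ketone by axial attack from the face syn to C8, since the opposite face is blocked by the axial C7 on C1, which should give the equatorial (2R) alcohol as is usual for 2,2-disubstituted cyclohexanones.

Step 13
Reactants: 18 diol; 19 umbelliferone
Product: 20 7-{[(2E)-5-[(1R,2R,5S,8R)-2-hydroxy-1,5-dimethyl-6-oxabicyclo[3.2.1]octan-8-yl]-3-methylpent-2-en-1-yl]oxy}-2H-chromen-2-one (target)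
Conditions: 19 (1.1 equiv), PPh3 (1.2 equiv), DIAD (1.2 equiv), THF, 0 °C → rt
Reagents that add atoms: none
Why: Mitsunobu etherification: the acidic phenol displaces the activated primary allylic hydroxyl by direct SN2 attack with the alkene geometry kept, while the equatorial C2 hydroxyl next to quaternary C1 is too hindered to compete at near-stoichiometric reagent loading, so it needs no protecting group.

Compound list
1 | (E)-geranylacetone, (5E)-6,10-dimethylundeca-5,9-dien-2-one | CC(C)=CCC/C(C)=C/CCC(C)=O | starting material
2 | (5E)-9-bromo-10-hydroxy-6,10-dimethylundec-5-en-2-one (racemic) | CC(C)(O)C(Br)CC/C(C)=C/CCC(C)=O | intermediate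
3 | (5E)-9,10-epoxy-6,10-dimethylundec-5-en-2-one (racemic) | CC1(C)OC1CC/C(C)=C/CCC(C)=O | intermediate
4 | (5E)-9,10-dihydroxy-6,10-dimethylundec-5-en-2-one (racemic, not isolated) | CC(C)(O)C(O)CC/C(C)=C/CCC(C)=O | intermediate
5 | (4E)-4-methyl-8-oxonon-4-enal | O=CCC/C(C)=C/CCC(C)=O | intermediate
6 | (+)-8-phenylmenthol, (1S,2R,5S)-5-methyl-2-(2-phenylpropan-2-yl)cyclohexan-1-ol | O[C@H]1C[C@@H](C)CC[C@@H]1C(C)(C)c1ccccc1 | starting material
7 | propionyl chloride | CCC(Cl)=O | starting material
8 | (1S,2R,5S)-8-phenylmenthyl propionate | CCC(=O)O[C@H]1C[C@@H](C)CC[C@@H]1C(C)(C)c1ccccc1 | intermediate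
9 | lithium enolate of 8 (methyl trans to OLi, not isolated) | C/C=C(/[O-])O[C@H]1C[C@@H](C)CC[C@@H]1C(C)(C)c1ccccc1.[Li+] | intermediate
10 | 8-phenylmenthyl (6E)-3-hydroxy-2,6-dimethyl-10-oxoundec-6-enoate (mixture at chain C2 and C3) | CC(=O)CC/C=C(\C)CCC(O)C(C)C(=O)O[C@H]1C[C@@H](C)CC[C@@H]1C(C)(C)c1ccccc1 | intermediate
11 | 8-phenylmenthyl (6E)-2,6-dimethyl-3,10-dioxoundec-6-enoate (epimers at chain C2) | CC(=O)CC/C=C(\C)CCC(=O)C(C)C(=O)O[C@H]1C[C@@H](C)CC[C@@H]1C(C)(C)c1ccccc1 | intermediate
12 | bicyclic 7-(8-phenylmenthyloxy) dialkoxycarbenium acetate (not isolated) | CC(=O)CC[C@@H]1[C@]2(C)C(O[C@H]3C[C@@H](C)CC[C@@H]3C(C)(C)c3ccccc3)=[O+][C@@]1(C)CCC2=O.CC(=O)[O-] | intermediate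
13 | (1S,5S,8R)-1,5-dimethyl-8-(3-oxobutyl)-6-oxabicyclo[3.2.1]octane-2,7-dione | CC(=O)CC[C@@H]1[C@]2(C)C(=O)O[C@@]1(C)CCC2=O | intermediate
14 | (1S,5S,8R)-8-(3-hydroxybutyl)-1,5-dimethyl-6-oxabicyclo[3.2.1]octane-2,7-diol (epimers at C2, C7, C11) | CC(O)CC[C@@H]1[C@]2(C)C(O)O[C@@]1(C)CCC2O | intermediate
15 | (1R,5S,8R)-8-(3-hydroxybutyl)-1,5-dimethyl-6-oxabicyclo[3.2.1]octan-2-ol (epimers at C2, C11) | CC(O)CC[C@@H]1[C@]2(C)CO[C@@]1(C)CCC2O | intermediate
16 | (1R,5S,8R)-1,5-dimethyl-8-(3-oxobutyl)-6-oxabicyclo[3.2.1]octan-2-one | CC(=O)CC[C@@H]1[C@]2(C)CO[C@@]1(C)CCC2=O | intermediate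
17 | ethyl (2E)-5-[(1R,5S,8R)-1,5-dimethyl-2-oxo-6-oxabicyclo[3.2.1]octan-8-yl]-3-methylpent-2-enoate | CCOC(=O)/C=C(\C)CC[C@@H]1[C@]2(C)CO[C@@]1(C)CCC2=O | intermediate
18 | (1R,2R,5S,8R)-8-[(3E)-5-hydroxy-3-methylpent-3-en-1-yl]-1,5-dimethyl-6-oxabicyclo[3.2.1]octan-2-ol | C/C(=C\CO)CC[C@@H]1[C@]2(C)CO[C@@]1(C)CC[C@H]2O | intermediate
19 | umbelliferone, 7-hydroxy-2H-chromen-2-one | Oc1ccc2ccc(=O)oc2c1 | starting material
20 | CNP0178104.1, (1R,2R,5S,8R), (E) | C/C(=C\COc1ccc2ccc(=O)oc2c1)CC[C@@H]1[C@]2(C)CO[C@@]1(C)CC[C@H]2O | target

Total step count: 13. Longest linear sequence: 12 (steps 1–3 and 5–13). Step 4 is a one-step side branch.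

Steps most likely to fail

1. Step 7.
- What may go wrong: proton loss from the C5 cation, or copper-mediated elimination, may outrun lactone closure. The side-chain ketone oxygen may compete for the cation. Imperfect shielding of one radical face would lower the enantiomeric purity at a point where the auxiliary has already left, so chromatography could not repair it.
- Fallback, from 11 back to 13: the two ring closures are separated. Cyclisation of 11 with Mn(OAc)3·2H2O and a full equivalent of Cu(OAc)2·H2O in AcOH is allowed to end in its usual way, by oxidative elimination. This gives the exocyclic-methylene keto ester F1, which keeps the auxiliary. The product of attack on the wrong face is then a diastereomer and can be removed on silica or by crystallisation. TsOH·H2O in CH2Cl2 then protonates the 1,1-disubstituted alkene at its CH2 end. The axial ester closes on the C5 cation, and the hydrate water frees 6 and gives 13. This last event is the acid-catalysed lactonisation of a γ,δ-unsaturated ester.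

2. Step 9.
- What may go wrong: the side-chain hydroxyl may add to the ionised C7 and divert the reduction towards a seven-membered or ring-opened ether. Reaction at the neopentyl position may also be so slow that the tertiary C5–O6 bond begins to ionise.
- Fallback, from 14 back to 15: all three hydroxyl groups are first acetylated (Ac2O, DMAP, pyridine) to the triacetate F2. Et3SiH/BF3·OEt2 then removes only the acetal-type C7 acetate, a better leaving group that departs at lower temperature from a substrate without free hydroxyl groups. This gives the diacetate F3. K2CO3 in MeOH at 40 °C returns 15.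

3. Step 11.
- What may go wrong: (E)-selectivity may erode, because the two flanks of a methyl ketone differ little in size. Long reaction times may also let the anion begin to engage the ring ketone.
- Fallback, from 16 back to 18: the geometry is taken from a stereospecific syn-carbometalation instead of an olefination.
  - NaBH4 in MeOH reduces both ketones, with axial attack at C2, to the diol F4.
  - TEMPO (catalytic) with PhI(OAc)2 oxidises only the unhindered side-chain carbinol, giving the hydroxy ketone F5.
  - TBSOTf and 2,6-lutidine give the silyl ether F6.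
  - LiN(iPr)2 at −78 °C followed by ClP(O)(OEt)2 gives the terminal enol phosphate F7, which two further equivalents of LiN(iPr)2 eliminate in the same flask to the terminal alkyne F8.
  - Negishi carboalumination (Me3Al, Cp2ZrCl2, CH2Cl2), followed by n-BuLi and (CH2O)n, gives the (E)-allylic alcohol silyl ether F9.
  - Bu4NF in THF returns 18.

Further compounds
F1 | step 7 | 8-phenylmenthyl 1-methyl-5-methylene-2-oxo-6-(3-oxobutyl)cyclohexane-1-carboxylate with C1 and C8 configured as in 13 | CC(=O)CC[C@H]1C(=C)CCC(=O)[C@@]1(C)C(=O)O[C@H]1C[C@@H](C)CC[C@@H]1C(C)(C)c1ccccc1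
F2 | step 9 | triacetate of 14 (epimers at C2, C7, C11) | CC(OC(C)=O)CC[C@@H]1[C@]2(C)C(OC(C)=O)O[C@@]1(C)CCC2OC(C)=O
F3 | step 9 | diacetate of 15 (epimers at C2, C11) | CC(OC(C)=O)CC[C@@H]1[C@]2(C)CO[C@@]1(C)CCC2OC(C)=O
F4 | step 11 | (1R,2R,5S,8R)-8-(3-hydroxybutyl)-1,5-dimethyl-6-oxabicyclo[3.2.1]octan-2-ol (epimers at C11) | CC(O)CC[C@@H]1[C@]2(C)CO[C@@]1(C)CC[C@H]2O
F5 | step 11 | 4-[(1R,2R,5S,8R)-2-hydroxy-1,5-dimethyl-6-oxabicyclo[3.2.1]octan-8-yl]butan-2-one | CC(=O)CC[C@@H]1[C@]2(C)CO[C@@]1(C)CC[C@H]2O
F6 | step 11 | C2 tert-butyldimethylsilyl ether of F5 | CC(=O)CC[C@@H]1[C@]2(C)CO[C@@]1(C)CC[C@H]2O[Si](C)(C)C(C)(C)C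
F7 | step 11 | terminal diethyl enol phosphate of F6 | C=C(CC[C@@H]1[C@]2(C)CO[C@@]1(C)CC[C@H]2O[Si](C)(C)C(C)(C)C)OP(=O)(OCC)OCC
F8 | step 11 | 8-(but-3-yn-1-yl) bicyclic ether, C2 silyl ether | C#CCC[C@@H]1[C@]2(C)CO[C@@]1(C)CC[C@H]2O[Si](C)(C)C(C)(C)C
F9 | step 11 | C2 tert-butyldimethylsilyl ether of 18 | C/C(=C\CO)CC[C@@H]1[C@]2(C)CO[C@@]1(C)CC[C@H]2O[Si](C)(C)C(C)(C)C
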